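A direct plan would join the two B rings early as a diaryl ether by SNAr, with one of two formyl groups masked as an acetal (A1). It would build the flavone on the free aldehyde through a 2′-hydroxychalcone, unmask the second aldehyde and condense it to a second chalcone (A2). Ring C of the flavanone would then be closed by oxa-Michael addition to the racemate (A3), which would be resolved.
Its weakest steps would be:
- the resolution of racemic A3, which would discard at least half of the most advanced intermediate;
- the oxa-Michael closure of A2, an equilibrium between chalcone and flavanone that would rarely go to completion and would form C2 without control;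
- the masking and unmasking of one formyl group in A1, two operations that would add length and no complexity.

The route rests on the C2–C1′ bond of the flavanone. Ring C is taken ready-made as 5-hydroxy-7-methoxychromone, whose O1–C2=C3–C4=O unit is a vinylogous ester with an unsubstituted β-carbon, and ring B arrives as an arylboronic acid that already carries the diaryl ether and the finished flavone. One enantioselective palladium-catalysed conjugate arylation would join the two halves and set C2, the only stereocentre, in the same operation. Since no chalcone is closed, there is no equilibrium cyclisation, no racemate and nothing to resolve; and since the diaryl ether carries a single ester arm, no formyl group has to be masked.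

Key step: step 7

Assumption: the sense of induction in step 7 is taken from the usual quadrant model of palladium–pyridine-oxazoline catalysts, by which the (R)-ligand should deliver the aryl group to the Re face of C2; should a test with phenylboronic acid show the opposite sense, the (S)-ligand would be used.

Step 1
Reactants: 1 2-(benzyloxy)-5-bromobenzaldehyde
Product: 3 2-(benzyloxy)-5-bromophenol, via aryl formate 2 (not isolated)
Conditions: mCPBA (1.3 equiv), CH2Cl2, 0 °C to rt, 12 h; aq NaHCO3 wash; then K2CO3 (0.2 equiv), MeOH, rt, 1 h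
Reagents that add atoms: mCPBA, O=C(OO)c1cccc(Cl)c1
Why: Baeyer–Villiger oxidation of an electron-rich benzaldehyde (Dakin-type), in which the ortho-benzyloxy aryl group migrates in preference to hydrogen in the Criegee adduct to give formate 2, which catalytic carbonate in methanol transesterifies to the phenol.

Step 2
Reactants: 3 2-(benzyloxy)-5-bromophenol; 4 ethyl 4-fluorobenzoate
Product: 5 ethyl 4-[2-(benzyloxy)-5-bromophenoxy]benzoate
Conditions: 4 (1.2 equiv), Cs2CO3 (1.5 equiv), dry DMSO, 110 °C, N2, 16 h
Reagents that add atoms: none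
Why: Nucleophilic aromatic substitution by addition–elimination, in which the para-ethoxycarbonyl group stabilises the Meisenheimer adduct and fluoride leaves, while the unactivated aryl bromide and the benzyl ether are untouched.

Step 3
Reactants: 6 2,4,6-trihydroxyacetophenone
Product: 7 1-[2,4-bis(benzyloxy)-6-hydroxyphenyl]ethanone
Conditions: BnBr (2.05 equiv), K2CO3 (2.2 equiv), DMF, rt to 50 °C, 12 h
Reagents that add atoms: benzyl bromide, BrCc1ccccc1
Why: Williamson etherification that should stop at the bis-ether because the remaining hydroxyl is hydrogen-bonded to the acetyl carbonyl and is the least nucleophilic.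

Step 4
Reactants: 7 1-[2,4-bis(benzyloxy)-6-hydroxyphenyl]ethanone; 5 ethyl 4-[2-(benzyloxy)-5-bromophenoxy]benzoate
Product: 9 5,7-bis(benzyloxy)-2-{4-[2-(benzyloxy)-5-bromophenoxy]phenyl}-4H-chromen-4-one, via 1,3-diketone 8 (not isolated)
Conditions: 7 (1.0 equiv), LiN(SiMe3)2 (1 M in THF, 3.5 equiv), THF, −78 to −10 °C, 1 h; 5 (1.05 equiv), −78 °C to rt, 12 h; 1 M HCl to pH 3; crude 8, p-TsOH·H2O (0.2 equiv), toluene, 90 °C, 2 h
Reagents that add atoms: none
Why: Crossed Claisen condensation of the lithium phenoxide–enolate of 7 with the non-enolisable ester 5, driven by deprotonation of the 1,3-diketone, followed by acid-catalysed cyclodehydration (attack of the phenol on the aroyl carbonyl and loss of water) that closes the flavone pyranone; no stereocentre is formed.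

Step 5
Reactants: 9 5,7-bis(benzyloxy)-2-{4-[2-(benzyloxy)-5-bromophenoxy]phenyl}-4H-chromen-4-one
Product: 10 {4-(benzyloxy)-3-[4-(5,7-bis(benzyloxy)-4-oxo-4H-chromen-2-yl)phenoxy]phenyl}boronic acid
Conditions: B2(OH)4 (3.0 equiv), PdCl(2′-aminobiphenyl-2-yl)(XPhos) (second-generation XPhos palladacycle, divalent palladium, 2 mol %), XPhos (2-dicyclohexylphosphino-2′,4′,6′-triisopropylbiphenyl, 4 mol %), KOAc (3.0 equiv), EtOH/THF (3:1), 70 °C, 3 h; dilute HCl work-up
Reagents that add atoms: tetrahydroxydiboron, OB(O)B(O)O
Why: Miyaura-type borylation of an aryl bromide with tetrahydroxydiboron (oxidative addition to zerovalent palladium, acetate-assisted transmetalation from the B–B bond, reductive elimination), which should give the boronic acid directly under weakly basic conditions that leave the flavone, the diaryl ether and the benzyl ethers intact.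

Step 6
Reactants: 11 5,7-dihydroxy-4H-chromen-4-one
Product: 12 5-hydroxy-7-methoxy-4H-chromen-4-one
Conditions: MeI (1.1 equiv), K2CO3 (1.1 equiv), acetone, 40 °C, 6 h
Reagents that add atoms: iodomethane, CI
Why: Williamson O-methylation selective for the 7-OH, the more acidic vinylogous carboxylic acid hydroxyl, because the 5-OH is locked in a hydrogen bond to the C4 carbonyl.

Step 7
Reactants: 12 5-hydroxy-7-methoxy-4H-chromen-4-one; 10 {4-(benzyloxy)-3-[4-(5,7-bis(benzyloxy)-4-oxo-4H-chromen-2-yl)phenoxy]phenyl}boronic acid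
Product: 13 (2S)-2-{4-(benzyloxy)-3-[4-(5,7-bis(benzyloxy)-4-oxo-4H-chromen-2-yl)phenoxy]phenyl}-5-hydroxy-7-methoxychroman-4-one
Conditions: 10 (1.0 equiv), 12 (2.5 equiv), Pd(OCOCF3)2 (10 mol %), (R)-t-BuPyOx [(R)-4-tert-butyl-2-(pyridin-2-yl)-4,5-dihydrooxazole, 12 mol %], NH4PF6 (30 mol %), H2O (5 equiv), ClCH2CH2Cl, 50 °C, air, 24 h
Reagents that add atoms: none
Why: The arylboronic acid transmetalates to the cationic divalent palladium–pyridine-oxazoline complex, the chromone C2=C3 bond coordinates and inserts into the Pd–aryl bond (syn-carbopalladation, aryl to C2), and the resulting C3-palladium enolate is protonated by water, which returns the divalent palladium catalyst without any redox change. The closest known reaction type is the palladium/pyridine-oxazoline-catalysed asymmetric conjugate addition of arylboronic acids to chromones and cyclic enones (a Hayashi–Miyaura-type 1,4-addition). No ring is closed: ring C is present from the start as the chromone, and the step forms the exocyclic C2–C1′ bond that joins it to ring B and, through ring B, to the whole flavone half. The new stereocentre C2 is controlled by the catalyst alone, the tert-butyl group of the (R)-oxazoline blocking one quadrant so that the aryl group migrates to the Re face of C2, which gives (2S). The step needs chemoselectivity between two enone-type acceptors, and the substrate secures it because C2 of 12 is an unsubstituted β-carbon whereas C2 of the flavone in 10 is fully substituted and aryl-conjugated and would have to become a quaternary centre. The chelated 5-OH should stay protonated in the weakly acidic, base-free medium, so it should neither bind palladium strongly nor allow retro-oxa-Michael opening and racemisation of the product, and the excess of 12 should outrun protodeboronation of 10.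

Step 8
Reactants: 13 (2S)-2-{4-(benzyloxy)-3-[4-(5,7-bis(benzyloxy)-4-oxo-4H-chromen-2-yl)phenoxy]phenyl}-5-hydroxy-7-methoxychroman-4-one
Product: 14 (2S)-2-{3-[4-(5,7-dihydroxy-4-oxo-4H-chromen-2-yl)phenoxy]-4-hydroxyphenyl}-5-hydroxy-7-methoxychroman-4-one (target)
Conditions: H2 (1 atm), Pd/C (10 wt % Pd), EtOAc/MeOH (1:1), rt, 2–4 h (monitored); filtration through Celite
Reagents that add atoms: none
Why: Heterogeneous hydrogenolysis of the three benzyl aryl ethers under neutral conditions, which should spare the methyl ether, the diaryl ether, the flavone C2=C3 bond and both carbonyl groups and, in the absence of acid or base, should not open ring C or racemise C2.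

**Compound list**
1 | 2-(benzyloxy)-5-bromobenzaldehyde | O=Cc1cc(Br)ccc1OCc1ccccc1 | starting material
2 | 2-(benzyloxy)-5-bromophenyl formate (aryl formate, not isolated) | O=COc1cc(Br)ccc1OCc1ccccc1 | intermediate
3 | 2-(benzyloxy)-5-bromophenol | Oc1cc(Br)ccc1OCc1ccccc1 | intermediate
4 | ethyl 4-fluorobenzoate | CCOC(=O)c1ccc(F)cc1 | starting material
5 | ethyl 4-[2-(benzyloxy)-5-bromophenoxy]benzoate | CCOC(=O)c1ccc(Oc2cc(Br)ccc2OCc2ccccc2)cc1 | intermediate
6 | 2,4,6-trihydroxyacetophenone | CC(=O)c1c(O)cc(O)cc1O | starting material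
7 | 1-[2,4-bis(benzyloxy)-6-hydroxyphenyl]ethanone | CC(=O)c1c(O)cc(OCc2ccccc2)cc1OCc1ccccc1 | intermediate
8 | 1-[2,4-bis(benzyloxy)-6-hydroxyphenyl]-3-{4-[2-(benzyloxy)-5-bromophenoxy]phenyl}propane-1,3-dione (1,3-diketone, not isolated) | O=C(CC(=O)c1ccc(Oc2cc(Br)ccc2OCc2ccccc2)cc1)c1c(O)cc(OCc2ccccc2)cc1OCc1ccccc1 | intermediate
9 | 5,7-bis(benzyloxy)-2-{4-[2-(benzyloxy)-5-bromophenoxy]phenyl}-4H-chromen-4-one | O=c1cc(-c2ccc(Oc3cc(Br)ccc3OCc3ccccc3)cc2)oc2cc(OCc3ccccc3)cc(OCc3ccccc3)c12 | intermediate
10 | {4-(benzyloxy)-3-[4-(5,7-bis(benzyloxy)-4-oxo-4H-chromen-2-yl)phenoxy]phenyl}boronic acid | OB(O)c1ccc(OCc2ccccc2)c(Oc2ccc(-c3cc(=O)c4c(OCc5ccccc5)cc(OCc5ccccc5)cc4o3)cc2)c1 | intermediate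
11 | 5,7-dihydroxy-4H-chromen-4-one | O=c1ccoc2cc(O)cc(O)c12 | starting material
12 | 5-hydroxy-7-methoxy-4H-chromen-4-one | COc1cc(O)c2c(c1)occc2=O | intermediate
13 | (2S)-2-{4-(benzyloxy)-3-[4-(5,7-bis(benzyloxy)-4-oxo-4H-chromen-2-yl)phenoxy]phenyl}-5-hydroxy-7-methoxychroman-4-one | COc1cc(O)c2c(c1)O[C@H](c1ccc(OCc3ccccc3)c(Oc3ccc(-c4cc(=O)c5c(OCc6ccccc6)cc(OCc6ccccc6)cc5o4)cc3)c1)CC2=O | intermediate
14 | (2S)-2-{3-[4-(5,7-dihydroxy-4-oxo-4H-chromen-2-yl)phenoxy]-4-hydroxyphenyl}-5-hydroxy-7-methoxychroman-4-one | COc1cc(O)c2c(c1)O[C@H](c1ccc(O)c(Oc3ccc(-c4cc(=O)c5c(O)cc(O)cc5o4)cc3)c1)CC2=O | target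

Total step count: 8 steps. Longest linear sequence: 6 steps (steps 1, 2, 4, 5, 7, 8).

**Steps most likely to fail**

Step 7. The 5-hydroxy-4-oxo unit may sequester the palladium catalyst, protodeboronation of 10 may outpace insertion into the electron-rich chromone, or facial selectivity may be insufficient. The fallback sets out from 12, which would be O-benzylated (BnBr, K2CO3, DMF, 60 °C) to 5-(benzyloxy)-7-methoxy-4H-chromen-4-one F1. The aryl group of 10 would then be transferred to F1 under monovalent rhodium catalysis ([RhCl(C2H4)2]2, an electron-poor atropisomeric diphosphine of the antipode that gives 2S, toluene/H2O, rt). In this manifold boron transmetalates to a rhodium hydroxide, the aryl–rhodium species inserts the enone and the oxa-π-allyl is hydrolysed, so no Lewis-acidic palladium and no free chelating phenol are present. This would give (2S)-5-(benzyloxy)-2-{4-(benzyloxy)-3-[4-(5,7-bis(benzyloxy)-4-oxo-4H-chromen-2-yl)phenoxy]phenyl}-7-methoxychroman-4-one F2, whose hydrogenolysis under the conditions of step 8 would come back to the route at 14.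

Step 5. Protodeboronation may occur, the diboron reagent in ethanol may act as a hydrogen source that reduces the flavone C2=C3 bond or cleaves benzyl ethers, and a free boronic acid that forms anhydrides may be hard to purify. The fallback sets out from 9. Miyaura borylation with bis(pinacolato)diboron in an aprotic medium (PdCl2(dppf), KOAc, dioxane, 90 °C) would give the chromatographable 5,7-bis(benzyloxy)-2-{4-[2-(benzyloxy)-5-(4,4,5,5-tetramethyl-1,3,2-dioxaborolan-2-yl)phenoxy]phenyl}-4H-chromen-4-one F3. Oxidative cleavage of the pinacol unit (NaIO4, NH4OAc, acetone/H2O, rt) would come back to the route at 10.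

Step 4. The intermolecular Claisen condensation of the hindered, electron-rich ketone enolate with an unactivated ester may stay incomplete, and the acid-labile 5-O-benzyl group may be lost during cyclodehydration. The fallback sets out from 5. Saponification (LiOH, THF/H2O, rt) would give 4-[2-(benzyloxy)-5-bromophenoxy]benzoic acid F4. Carbodiimide esterification with 7 (EDC·HCl, DMAP, CH2Cl2, rt) would give 2-acetyl-3,5-bis(benzyloxy)phenyl 4-[2-(benzyloxy)-5-bromophenoxy]benzoate F5. Baker–Venkataraman rearrangement of F5 (KOH, pyridine, 50 °C), an intramolecular acyl transfer to the ketone enolate, would come back to the route at 8, which would be cyclised with NaOAc in AcOH if sulfonic acid proves too harsh.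

**Further compounds**
F1 | step 7 | 5-(benzyloxy)-7-methoxy-4H-chromen-4-one | COc1cc(OCc2ccccc2)c2c(c1)occc2=O
F2 | step 7 | (2S)-5-(benzyloxy)-2-{4-(benzyloxy)-3-[4-(5,7-bis(benzyloxy)-4-oxo-4H-chromen-2-yl)phenoxy]phenyl}-7-methoxychroman-4-one | COc1cc(OCc2ccccc2)c2c(c1)O[C@H](c1ccc(OCc3ccccc3)c(Oc3ccc(-c4cc(=O)c5c(OCc6ccccc6)cc(OCc6ccccc6)cc5o4)cc3)c1)CC2=O
F3 | step 5 | 5,7-bis(benzyloxy)-2-{4-[2-(benzyloxy)-5-(4,4,5,5-tetramethyl-1,3,2-dioxaborolan-2-yl)phenoxy]phenyl}-4H-chromen-4-one | CC1(C)OB(c2ccc(OCc3ccccc3)c(Oc3ccc(-c4cc(=O)c5c(OCc6ccccc6)cc(OCc6ccccc6)cc5o4)cc3)c2)OC1(C)C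
F4 | step 4 | 4-[2-(benzyloxy)-5-bromophenoxy]benzoic acid | OC(=O)c1ccc(Oc2cc(Br)ccc2OCc2ccccc2)cc1
F5 | step 4 | 2-acetyl-3,5-bis(benzyloxy)phenyl 4-[2-(benzyloxy)-5-bromophenoxy]benzoate | CC(=O)c1c(OC(=O)c2ccc(Oc3cc(Br)ccc3OCc3ccccc3)cc2)cc(OCc2ccccc2)cc1OCc1ccccc1
A1 | direct plan | 4-[2-(benzyloxy)-5-(1,3-dioxolan-2-yl)phenoxy]benzaldehyde | O=Cc1ccc(Oc2cc(C3OCCO3)ccc2OCc2ccccc2)cc1
A2 | direct plan | 2-{4-[2-(benzyloxy)-5-{(E)-3-[2-(benzyloxy)-6-hydroxy-4-methoxyphenyl]-3-oxoprop-1-enyl}phenoxy]phenyl}-5,7-bis(benzyloxy)-4H-chromen-4-one | COc1cc(O)c(C(=O)/C=C/c2ccc(OCc3ccccc3)c(Oc3ccc(-c4cc(=O)c5c(OCc6ccccc6)cc(OCc6ccccc6)cc5o4)cc3)c2)c(OCc2ccccc2)c1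
A3 | direct plan | racemic 5-(benzyloxy)-2-[4-(benzyloxy)-3-{4-[5,7-bis(benzyloxy)-4-oxo-4H-chromen-2-yl]phenoxy}phenyl]-7-methoxychroman-4-one | COc1cc(OCc2ccccc2)c2c(c1)OC(c1ccc(OCc3ccccc3)c(Oc3ccc(-c4cc(=O)c5c(OCc6ccccc6)cc(OCc6ccccc6)cc5o4)cc3)c1)CC2=O
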